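## Retrosynthetic overview

- Feature: on the seven-membered ε-lactone ring (O–C12–C13–C14–C1–C15–C17) the lactone oxygen on methyl-bearing quaternary C12 is anti to the C11 hydroxyl. This is the pattern left when a C17 carboxylic acid opens an (E)-derived 11,12-epoxide at C12 with inversion.
- Target 30 ⇐ triol lactone 24 by late C16 methylenation; 24 ⇐ keto aldehyde 23 by SmI2 pinacol closure of C3–C4 (14-membered carbocycle, formed second).
- 23 ⇐ hydroxy lactone 22 ⇐ epoxy acid 21 by 7-exo epoxide opening (seven-membered lactone, formed first).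
- 21 ⇐ Wittig union at C13=C14, then diimide, of epoxy aldehyde 5 (nerylacetone; SeO2, Sharpless epoxidation) with phosphonium salt 17 (organocatalytic malonate Michael sets C1; Barton iododecarboxylation makes C14).

Key step: step 16

Remark: atoms are labelled by cembrane numbering (C1 ring-fusion CH, C12 lactone-bearing carbon, C15–C17 lactone arm, C16 exocyclic CH2); the C3 aldehyde and the C4 ketone are both carried as 1,3-dioxolanes so that one hydrolysis unveils the keto aldehyde.

## Route

Step 1
Reactants: 1 nerylacetone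
Product: 2 2-[(3Z)-4,8-dimethylnona-3,7-dien-1-yl]-2-methyl-1,3-dioxolane
Conditions: ethylene glycol, PPTS (cat.), benzene, reflux (Dean–Stark)
Reagents that add atoms: ethylene glycol, OCCO
Why: Acid-catalysed ketalisation with azeotropic removal of water masks the methyl ketone, and pyridinium tosylate is too weak an acid to isomerise the (Z)-trisubstituted alkene.

Step 2
Reactants: 2 nerylacetone ketal
Product: 3 (2E,6Z)-2,6-dimethyl-9-(2-methyl-1,3-dioxolan-2-yl)nona-2,6-dien-1-ol
Conditions: SeO2 (cat.), tBuOOH, salicylic acid (cat.), CH2Cl2, 0 °C to rt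
Reagents that add atoms: tert-butyl hydroperoxide, CC(C)(C)OO (oxygen, relayed by selenium dioxide, O=[Se]=O)
Why: Selenium dioxide allylic oxidation (ene reaction, then [2,3]-sigmatropic shift) attacks the (E)-methyl group of the terminal isopropylidene unit in preference to the internal alkene and gives the (E)-allylic alcohol, the reaction being stopped at partial conversion to limit over-oxidation.

Step 3
Reactants: 3 (E)-allylic alcohol
Product: 4 [(2S,3S)-2-methyl-3-[(3Z)-3-methyl-6-(2-methyl-1,3-dioxolan-2-yl)hex-3-en-1-yl]oxiran-2-yl]methanol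
Conditions: Ti(OiPr)4 (10 mol%), L-(+)-diethyl tartrate (12 mol%), tBuOOH, 4 Å MS, CH2Cl2, −20 °C
Reagents that add atoms: tert-butyl hydroperoxide, CC(C)(C)OO
Why: Katsuki–Sharpless asymmetric epoxidation acts only on the alkene of the allylic alcohol, and the L-(+)-tartrate complex delivers oxygen to the face that gives the (2S,3S)-epoxide, which is 12S,11S in cembrane numbering.

Step 4
Reactants: 4 (2S,3S)-epoxy alcohol
Product: 5 (2R,3S)-2-methyl-3-[(3Z)-3-methyl-6-(2-methyl-1,3-dioxolan-2-yl)hex-3-en-1-yl]oxirane-2-carbaldehyde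
Conditions: Dess–Martin periodinane, pyridine, CH2Cl2, 0 °C to rt
Reagents that add atoms: none
Why: Dess–Martin oxidation of the primary alcohol under buffered conditions leaves epoxide, ketal and alkene untouched, and the quaternary α-carbon cannot epimerise (the descriptor changes to 2R only through the priority rules).

Step 5
Reactants: 6 3-(benzyloxy)propanal; 7 (triphenylphosphoranylidene)acetaldehyde
Product: 8 (2E)-5-(benzyloxy)pent-2-enal
Conditions: toluene, 80 °C
Reagents that add atoms: none
Why: Wittig olefination with the stabilised formyl ylide gives the (E)-enal.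

Step 6
Reactants: 8 (E)-enal; 9 dimethyl malonate
Product: 10 dimethyl 2-[(3R)-5-(benzyloxy)-1-oxopentan-3-yl]propanedioate
Conditions: (S)-2-[bis(3,5-bis(trifluoromethyl)phenyl)(trimethylsilyloxy)methyl]pyrrolidine (10 mol%), EtOH, 0 °C
Reagents that add atoms: none
Why: Iminium-catalysed Michael addition (diarylprolinol silyl ether organocatalysis): the diaryl(silyloxy)methyl group of the (S)-catalyst shields one face of the (E)-iminium ion of 8, so malonate adds to the open face of the β-carbon and sets C1 as R.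

Step 7
Reactants: 10 Michael adduct
Product: 11 dimethyl 2-[(2R)-4-(benzyloxy)-1-(1,3-dioxolan-2-yl)butan-2-yl]propanedioate
Conditions: ethylene glycol, PPTS (cat.), benzene, reflux (Dean–Stark)
Reagents that add atoms: ethylene glycol, OCCO
Why: Acid-catalysed acetalisation with azeotropic removal of water protects the aldehyde (the future C3), and the stereocentre, being β to every carbonyl group, is not at risk.

Step 8
Reactants: 11 malonate acetal
Product: 12 methyl (3R)-5-(benzyloxy)-3-(1,3-dioxolan-2-ylmethyl)pentanoate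
Conditions: LiCl, H2O, DMSO, 140 °C
Reagents that add atoms: none
Why: Krapcho dealkoxycarbonylation: chloride demethylates one malonate ester and the carboxylate loses CO2 under neutral conditions that spare the acetal and the benzyl ether.

Step 9
Reactants: 12 benzyl ether monoester
Product: 13 methyl (3R)-3-(1,3-dioxolan-2-ylmethyl)-5-hydroxypentanoate
Conditions: H2 (1 atm), 10% Pd/C, EtOAc, rt
Reagents that add atoms: none
Why: Hydrogenolysis of the benzyl ether under neutral conditions frees the primary alcohol without catalysing lactonisation of the δ-hydroxy ester, which is used at once.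

Step 10
Reactants: 13 hydroxy ester
Product: 14 (3S)-3-(1,3-dioxolan-2-ylmethyl)-5-methoxy-5-oxopentanoic acid
Conditions: TEMPO (cat.), PhI(OAc)2, MeCN/pH 7 phosphate buffer, rt
Reagents that add atoms: water, O
Why: TEMPO/PhI(OAc)2 oxidation takes the primary alcohol through the aldehyde hydrate to the acid, so the two acetic arms on C1 are now differentiated as acid and methyl ester (3S only through the priority rules).

Step 11
Reactants: 14 hemiester acid
Product: 16 methyl (3R)-4-(1,3-dioxolan-2-yl)-3-(iodomethyl)butanoate, via Barton ester 15 (not isolated)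
Conditions: 1-hydroxypyridine-2(1H)-thione, DCC, DMAP (cat.), CH2Cl2, 0 °C, dark; then CHI3, hν (tungsten lamp), 40 °C
Reagents that add atoms: iodoform, IC(I)I
Why: Barton decarboxylative iodination: the thiohydroxamate ester fragments to the primary C14 radical, which abstracts iodine from CHI3, so the C14 iodide is reached without a free γ-hydroxy ester that would lactonise, and C1 is not touched by the radical.

Step 12
Reactants: 16 iodide
Product: 17 [(2R)-2-(1,3-dioxolan-2-ylmethyl)-4-methoxy-4-oxobutyl]triphenylphosphonium iodide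
Conditions: PPh3, MeCN, reflux
Reagents that add atoms: triphenylphosphine, c1ccc(cc1)P(c1ccccc1)c1ccccc1
Why: SN2 quaternisation of triphenylphosphine by the primary iodide gives the phosphonium salt, as for simple 3-(alkoxycarbonyl)propyl halides.

Step 13
Reactants: 17 phosphonium iodide; 5 epoxy aldehyde
Product: 19 methyl (3R,4Z)-3-(1,3-dioxolan-2-ylmethyl)-5-[(2S,3S)-2-methyl-3-[(3Z)-3-methyl-6-(2-methyl-1,3-dioxolan-2-yl)hex-3-en-1-yl]oxiran-2-yl]pent-4-enoate, via phosphonium ylide 18 (not isolated)
Conditions: NaN(SiMe3)2, THF, −78 °C; then 5, −78 to 0 °C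
Reagents that add atoms: none
Why: Wittig olefination of the non-stabilised ylide with the non-enolisable epoxy aldehyde forms C13=C14 (mainly Z), the base removing the P–CH2 proton far faster than the ester α-proton; the geometry is of no consequence because the alkene is reduced next.

Step 14
Reactants: 19 vinyl epoxide ester
Product: 20 methyl (3R)-3-(1,3-dioxolan-2-ylmethyl)-5-[(2S,3S)-2-methyl-3-[(3Z)-3-methyl-6-(2-methyl-1,3-dioxolan-2-yl)hex-3-en-1-yl]oxiran-2-yl]pentanoate
Conditions: 2-nitrobenzenesulfonylhydrazide, Et3N, CH2Cl2, rt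
Reagents that add atoms: none
Why: Diimide reduction: concerted syn transfer of H2 saturates the 1,2-disubstituted C13=C14 alkene much faster than the trisubstituted C7=C8 alkene and does not hydrogenolyse the allylic epoxide.

Step 15
Reactants: 20 epoxy ester
Product: 21 (3R)-3-(1,3-dioxolan-2-ylmethyl)-5-[(2S,3S)-2-methyl-3-[(3Z)-3-methyl-6-(2-methyl-1,3-dioxolan-2-yl)hex-3-en-1-yl]oxiran-2-yl]pentanoic acid
Conditions: LiOH, THF/MeOH/H2O, 0 °C to rt; then NaHSO4 (aq) to pH 4, 0 °C
Reagents that add atoms: lithium hydroxide, [Li+].[OH-]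
Why: Saponification of the methyl ester by hydroxide, which does not open the trisubstituted epoxide at this temperature, followed by cold acidification gives the free epoxy acid.

Step 16
Reactants: 21 epoxy acid
Product: 22 (4R,7R)-4-(1,3-dioxolan-2-ylmethyl)-7-[(1S,4Z)-1-hydroxy-4-methyl-7-(2-methyl-1,3-dioxolan-2-yl)hept-4-en-1-yl]-7-methyloxepan-2-one
Conditions: (1S)-(+)-camphor-10-sulfonic acid (10 mol%), CH2Cl2 (0.01 M), 0 °C; Et3N quench
Reagents that add atoms: none
Why: Protonation of the epoxide lets the C17 carboxyl oxygen attack C12, the methyl-bearing epoxide carbon that best supports positive charge, from the side opposite the breaking C12–O bond in a borderline SN2 opening, and loss of a proton gives the lactone with the C11 oxygen released as the free alcohol. The closest known reaction type is the acid-catalysed intramolecular opening of trisubstituted epoxides by carboxylic acids at the more substituted carbon. The seven-membered ring (O–C12–C13–C14–C1–C15–C17) closes in the 7-exo-tet mode, attack at C11 being an 8-endo closure. C12 is formed by inversion of the (S)-epoxide carbon set in the Sharpless step and becomes R, while C11 keeps its C–O bond and stays S. The step needs C12 over C11 attack, clean inversion, the carboxyl group outrunning the C7=C8 alkene (which is placed for a six-membered cation–olefin closure onto C12), and survival of both dioxolanes. The tertiary centre and the exo geometry secure the regiochemistry, while a catalytic sulfonic acid in dry CH2Cl2 at 0 °C and high dilution should keep the opening concerted, so that the internal oxygen nucleophile and not the π bond or an ionised acetal captures the epoxide.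

Step 17
Reactants: 22 hydroxy lactone bis-dioxolane
Product: 23 2-[(4R,7R)-7-[(1S,4Z)-1-hydroxy-4-methyl-8-oxonon-4-en-1-yl]-7-methyl-2-oxooxepan-4-yl]acetaldehyde
Conditions: p-TsOH·H2O (20 mol%), acetone/H2O (10:1), 40 °C
Reagents that add atoms: water, O
Why: Acid-catalysed acetal hydrolysis (transacetalisation to acetone) unveils the C3 aldehyde and the C4 ketone in one operation, the only free hydroxyl (C11) being unable to reach the lactone carbonyl through a favourable ring.

Step 18
Reactants: 23 keto aldehyde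
Product: 24 (1R,3R,4S,7Z,11S,12R)-3,4,11-trihydroxy-4,8,12-trimethyl-13-oxabicyclo[10.3.2]heptadec-7-en-14-one
Conditions: SmI2 (4 equiv), THF, rt, slow addition of 23 (final 0.002 M); then NaHCO3 (aq)
Reagents that add atoms: none
Why: Intramolecular pinacol coupling by divalent samarium: the aldehyde ketyl adds to the ketone within a samarium-bridged arrangement that holds the two oxygens syn, which should give the cis-3,4-diol and close the 14-membered ring, whereas the face of attack relative to C1 (hence 3R,4S) rests on the conformation imposed by the lactone bridge and is the main uncertainty of the route.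

Step 19
Reactants: 24 triol lactone
Product: 25 (1R,3R,4S,7Z,11S,12R)-4,8,12-trimethyl-3,4,11-tris[(triethylsilyl)oxy]-13-oxabicyclo[10.3.2]heptadec-7-en-14-one
Conditions: Et3SiOTf (6 equiv), 2,6-lutidine, CH2Cl2, −78 to 0 °C
Reagents that add atoms: triethylsilyl trifluoromethanesulfonate, CC[Si](CC)(CC)OS(=O)(=O)C(F)(F)F
Why: Silylation with the silyl triflate covers the secondary C3 and C11 and the tertiary C4 hydroxyls, so that no alkoxide can attack the lactone carbonyl (the C3 oxygen would give the δ-lactone) during the enolate step.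

Step 20
Reactants: 25 tris-silyl ether
Product: 29 (1R,3R,4S,7Z,11S,12R)-4,8,12-trimethyl-15-methylidene-3,4,11-tris[(triethylsilyl)oxy]-13-oxabicyclo[10.3.2]heptadec-7-en-14-one, via lithium enolate 26 (not isolated), via Mannich base 27 (not isolated), via ammonium iodide 28 (not isolated)
Conditions: LiN(iPr)2, THF, −78 °C; Me2N=CH2 I, −78 °C to rt; then MeI, MeOH/CH2Cl2, rt; then NaHCO3 (aq), CH2Cl2
Reagents that add atoms: Eschenmoser's salt, C=[N+](C)C.[I-]
Why: Eschenmoser methylenation: the C15 lithium enolate of the lactone is aminomethylated by the iminium salt, the amine is quaternised with MeI, and base-induced β-elimination of trimethylamine gives the exocyclic C15=C16 alkene.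

Step 21
Reactants: 29 α-methylene lactone tris-silyl ether
Product: 30 (1R,3R,4S,7Z,11S,12R)-3,4,11-trihydroxy-4,8,12-trimethyl-15-methylidene-13-oxabicyclo[10.3.2]heptadec-7-en-14-one
Conditions: HF·pyridine, pyridine, THF, 0 °C to rt
Reagents that add atoms: none
Why: Fluoride-mediated cleavage of the three silyl ethers under buffered, weakly acidic conditions avoids the alkoxides that could translactonise to O3 or add to the α-methylene lactone.

## Compound list

1 | nerylacetone, (5Z)-6,10-dimethylundeca-5,9-dien-2-one | CC(=O)CC/C=C(/C)CCC=C(C)C | starting material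
2 | 2-[(3Z)-4,8-dimethylnona-3,7-dien-1-yl]-2-methyl-1,3-dioxolane | CC1(CC/C=C(/C)CCC=C(C)C)OCCO1 | intermediate
3 | (2E,6Z)-2,6-dimethyl-9-(2-methyl-1,3-dioxolan-2-yl)nona-2,6-dien-1-ol | CC1(CC/C=C(/C)CC/C=C(\C)CO)OCCO1 | intermediate
4 | [(2S,3S)-2-methyl-3-[(3Z)-3-methyl-6-(2-methyl-1,3-dioxolan-2-yl)hex-3-en-1-yl]oxiran-2-yl]methanol | OC[C@]1(C)O[C@H]1CC/C(C)=C\CCC2(C)OCCO2 | intermediate
5 | (2R,3S)-2-methyl-3-[(3Z)-3-methyl-6-(2-methyl-1,3-dioxolan-2-yl)hex-3-en-1-yl]oxirane-2-carbaldehyde | O=C[C@]1(C)O[C@H]1CC/C(C)=C\CCC2(C)OCCO2 | intermediate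
6 | 3-(benzyloxy)propanal | O=CCCOCc1ccccc1 | starting material
7 | (triphenylphosphoranylidene)acetaldehyde | O=CC=P(c1ccccc1)(c1ccccc1)c1ccccc1 | starting material
8 | (2E)-5-(benzyloxy)pent-2-enal | O=C/C=C/CCOCc1ccccc1 | intermediate
9 | dimethyl malonate | COC(=O)CC(=O)OC | starting material
10 | dimethyl 2-[(3R)-5-(benzyloxy)-1-oxopentan-3-yl]propanedioate | COC(=O)C(C(=O)OC)[C@@H](CC=O)CCOCc1ccccc1 | intermediate
11 | dimethyl 2-[(2R)-4-(benzyloxy)-1-(1,3-dioxolan-2-yl)butan-2-yl]propanedioate | COC(=O)C(C(=O)OC)[C@@H](CC1OCCO1)CCOCc1ccccc1 | intermediate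
12 | methyl (3R)-5-(benzyloxy)-3-(1,3-dioxolan-2-ylmethyl)pentanoate | COC(=O)C[C@@H](CC1OCCO1)CCOCc1ccccc1 | intermediate
13 | methyl (3R)-3-(1,3-dioxolan-2-ylmethyl)-5-hydroxypentanoate | COC(=O)C[C@@H](CC1OCCO1)CCO | intermediate
14 | (3S)-3-(1,3-dioxolan-2-ylmethyl)-5-methoxy-5-oxopentanoic acid | COC(=O)C[C@@H](CC1OCCO1)CC(=O)O | intermediate
15 | Barton ester of 14 (2-thioxopyridin-1(2H)-yl ester) | COC(=O)C[C@@H](CC1OCCO1)CC(=O)On1ccccc1=S | intermediate
16 | methyl (3R)-4-(1,3-dioxolan-2-yl)-3-(iodomethyl)butanoate | COC(=O)C[C@@H](CC1OCCO1)CI | intermediate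
17 | [(2R)-2-(1,3-dioxolan-2-ylmethyl)-4-methoxy-4-oxobutyl]triphenylphosphonium iodide | COC(=O)C[C@@H](CC1OCCO1)C[P+](c1ccccc1)(c1ccccc1)c1ccccc1.[I-] | intermediate
18 | phosphonium ylide of 17, methyl (3R)-4-(1,3-dioxolan-2-yl)-3-[(triphenylphosphoranylidene)methyl]butanoate | COC(=O)C[C@@H](CC1OCCO1)C=P(c1ccccc1)(c1ccccc1)c1ccccc1 | intermediate
19 | methyl (3R,4Z)-3-(1,3-dioxolan-2-ylmethyl)-5-[(2S,3S)-2-methyl-3-[(3Z)-3-methyl-6-(2-methyl-1,3-dioxolan-2-yl)hex-3-en-1-yl]oxiran-2-yl]pent-4-enoate | COC(=O)C[C@@H](CC1OCCO1)/C=C\[C@]2(C)O[C@H]2CC/C(C)=C\CCC3(C)OCCO3 | intermediate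
20 | methyl (3R)-3-(1,3-dioxolan-2-ylmethyl)-5-[(2S,3S)-2-methyl-3-[(3Z)-3-methyl-6-(2-methyl-1,3-dioxolan-2-yl)hex-3-en-1-yl]oxiran-2-yl]pentanoate | COC(=O)C[C@@H](CC1OCCO1)CC[C@]2(C)O[C@H]2CC/C(C)=C\CCC3(C)OCCO3 | intermediate
21 | (3R)-3-(1,3-dioxolan-2-ylmethyl)-5-[(2S,3S)-2-methyl-3-[(3Z)-3-methyl-6-(2-methyl-1,3-dioxolan-2-yl)hex-3-en-1-yl]oxiran-2-yl]pentanoic acid (key-step precursor) | OC(=O)C[C@@H](CC1OCCO1)CC[C@]2(C)O[C@H]2CC/C(C)=C\CCC3(C)OCCO3 | intermediate
22 | (4R,7R)-4-(1,3-dioxolan-2-ylmethyl)-7-[(1S,4Z)-1-hydroxy-4-methyl-7-(2-methyl-1,3-dioxolan-2-yl)hept-4-en-1-yl]-7-methyloxepan-2-one (key-step product) | O=C1C[C@@H](CC2OCCO2)CC[C@](C)([C@@H](O)CC/C(C)=C\CCC3(C)OCCO3)O1 | intermediate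
23 | 2-[(4R,7R)-7-[(1S,4Z)-1-hydroxy-4-methyl-8-oxonon-4-en-1-yl]-7-methyl-2-oxooxepan-4-yl]acetaldehyde | O=C1C[C@@H](CC=O)CC[C@](C)([C@@H](O)CC/C(C)=C\CCC(C)=O)O1 | intermediate
24 | (1R,3R,4S,7Z,11S,12R)-3,4,11-trihydroxy-4,8,12-trimethyl-13-oxabicyclo[10.3.2]heptadec-7-en-14-one | C1C(=O)O[C@]2(C)CC[C@@H]1C[C@@H](O)[C@@](C)(O)CC/C=C(/C)CC[C@@H]2O | intermediate
25 | (1R,3R,4S,7Z,11S,12R)-4,8,12-trimethyl-3,4,11-tris[(triethylsilyl)oxy]-13-oxabicyclo[10.3.2]heptadec-7-en-14-one | C1C(=O)O[C@]2(C)CC[C@@H]1C[C@@H](O[Si](CC)(CC)CC)[C@@](C)(O[Si](CC)(CC)CC)CC/C=C(/C)CC[C@@H]2O[Si](CC)(CC)CC | intermediate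
26 | lithium enolate of 25 (C15=C17 enolate) | C1=C([O-])O[C@]2(C)CC[C@@H]1C[C@@H](O[Si](CC)(CC)CC)[C@@](C)(O[Si](CC)(CC)CC)CC/C=C(/C)CC[C@@H]2O[Si](CC)(CC)CC.[Li+] | intermediate
27 | Mannich base, 15-[(dimethylamino)methyl] derivative of 25 (C15 epimers) | CN(C)CC1C(=O)O[C@]2(C)CC[C@@H]1C[C@@H](O[Si](CC)(CC)CC)[C@@](C)(O[Si](CC)(CC)CC)CC/C=C(/C)CC[C@@H]2O[Si](CC)(CC)CC | intermediate
28 | ammonium iodide, 15-[(trimethylammonio)methyl] derivative of 25 (C15 epimers) | C[N+](C)(C)CC1C(=O)O[C@]2(C)CC[C@@H]1C[C@@H](O[Si](CC)(CC)CC)[C@@](C)(O[Si](CC)(CC)CC)CC/C=C(/C)CC[C@@H]2O[Si](CC)(CC)CC.[I-] | intermediate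
29 | (1R,3R,4S,7Z,11S,12R)-4,8,12-trimethyl-15-methylidene-3,4,11-tris[(triethylsilyl)oxy]-13-oxabicyclo[10.3.2]heptadec-7-en-14-one | C=C1C(=O)O[C@]2(C)CC[C@@H]1C[C@@H](O[Si](CC)(CC)CC)[C@@](C)(O[Si](CC)(CC)CC)CC/C=C(/C)CC[C@@H]2O[Si](CC)(CC)CC | intermediate
30 | (1R,3R,4S,7Z,11S,12R)-3,4,11-trihydroxy-4,8,12-trimethyl-15-methylidene-13-oxabicyclo[10.3.2]heptadec-7-en-14-one (CNP0263298.1) | C=C1C(=O)O[C@]2(C)CC[C@@H]1C[C@@H](O)[C@@](C)(O)CC/C=C(/C)CC[C@@H]2O | target

## Step count and risks

Total step count: 21. Longest linear sequence: 17 steps (6 → 8 → … → 17 → 19 → … → 30; the nerylacetone branch to 5 is 4 steps).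

**Steps most likely to fail**

1. Step 18 (pinacol ring closure). The ketyl coupling may close the ring with poor control of the faces of aldehyde and ketone, so that up to four 3,4-diol diastereomers form. The aldehyde may also simply be reduced, after which the C3 alkoxide can translactonise. Fallback (ring closure by olefination, then reagent-controlled oxygenation), setting out from 23 and coming back at 24: low-valent titanium (TiCl3(DME)1.5, Zn–Cu, DME, reflux, slow addition) should close the ring by McMurry olefination to the (3E)-alkene F1, the geometry usually favoured in 14-membered rings. Shi epoxidation (D-fructose-derived ketone, KHSO5 as its triple salt, K2CO3 buffer, MeCN/dimethoxymethane, 0 °C) acts on (E)-trisubstituted alkenes much faster than on the (Z)-configured C7=C8 bond and should give the (3R,4R)-epoxide F2 under reagent control. Acid-catalysed hydrolysis (HClO4 cat., THF/H2O, 0 °C) then opens F2 at tertiary C4 with inversion to give the 3R,4S diol 24.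

2. Step 16 (key lactonisation). The protonated epoxide may be captured by the C7=C8 π bond in a six-membered cation–olefin closure, or rearrange (hydride shift to a C11 ketone, proton loss to an allylic alcohol) faster than the seven-membered ring closes. Fallback (a stronger internal oxygen nucleophile), setting out from 21 and coming back at 22: amide coupling (Me2NH·HCl, EDC·HCl, HOBt, iPr2NEt, CH2Cl2) gives the N,N-dimethylamide F3. With one equivalent of anhydrous p-TsOH in CH2Cl2 at −20 °C the amide oxygen, far more nucleophilic than a carboxyl oxygen, should open the epoxide at C12 in the same 7-exo mode with inversion to the cyclic iminium ether tosylate F4 (amide-assisted epoxide opening, a known route from epoxy amides to lactones). Hydrolysis in aqueous NaOAc/AcOH buffer releases dimethylamine and gives lactone 22.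

3. Step 20 (late methylenation, with the silylation of step 19 before it). Silylation of the tertiary C4 hydroxyl may be incomplete, or enolisation of the congested bicyclic lactone may be slow, so that silyl migration frees an alkoxide that attacks the lactone. Fallback (C16 installed before ring closure, no protecting groups), setting out from 22 and coming back at 30: the dianion of 22 (LiN(iPr)2, 2.2 equiv, THF, −78 °C) is aminomethylated with Eschenmoser's salt to the Mannich base F5 (C15 epimers). Both dioxolanes are hydrolysed (p-TsOH·H2O, 1.3 equiv, acetone/H2O) to the amino keto aldehyde F6. SmI2 closes the ring to the amino triol F7; a tertiary amine is inert to SmI2, whereas an α-methylene lactone would not be. MeI gives the ammonium iodide F8, and mild base (NaHCO3, CH2Cl2/H2O) eliminates trimethylamine to give 30 directly.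

## Further compounds

F1 | step 18 | (1R,3E,7Z,11S,12R)-11-hydroxy-4,8,12-trimethyl-13-oxabicyclo[10.3.2]heptadeca-3,7-dien-14-one | C1C(=O)O[C@]2(C)CC[C@@H]1C/C=C(\C)CC/C=C(/C)CC[C@@H]2O
F2 | step 18 | (3R,4R)-3,4-epoxide of F1 | C1C(=O)O[C@]2(C)CC[C@@H]1C[C@H]3O[C@]3(C)CC/C=C(/C)CC[C@@H]2O
F3 | step 16 | (3R)-3-(1,3-dioxolan-2-ylmethyl)-N,N-dimethyl-5-[(2S,3S)-2-methyl-3-[(3Z)-3-methyl-6-(2-methyl-1,3-dioxolan-2-yl)hex-3-en-1-yl]oxiran-2-yl]pentanamide | CN(C)C(=O)C[C@@H](CC1OCCO1)CC[C@]2(C)O[C@H]2CC/C(C)=C\CCC3(C)OCCO3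
F4 | step 16 | cyclic iminium ether of 22 (2-dimethyliminio-oxepane), tosylate salt | C[N+](C)=C1C[C@@H](CC2OCCO2)CC[C@](C)([C@@H](O)CC/C(C)=C\CCC3(C)OCCO3)O1.Cc1ccc(S(=O)(=O)[O-])cc1
F5 | step 20 | 3-[(dimethylamino)methyl] derivative of 22 (C15 epimers) | O=C1C(CN(C)C)[C@@H](CC2OCCO2)CC[C@](C)([C@@H](O)CC/C(C)=C\CCC3(C)OCCO3)O1
F6 | step 20 | 3-[(dimethylamino)methyl] derivative of 23 (C15 epimers) | O=C1C(CN(C)C)[C@@H](CC=O)CC[C@](C)([C@@H](O)CC/C(C)=C\CCC(C)=O)O1
F7 | step 20 | 15-[(dimethylamino)methyl] derivative of 24 (C15 epimers) | CN(C)CC1C(=O)O[C@]2(C)CC[C@@H]1C[C@@H](O)[C@@](C)(O)CC/C=C(/C)CC[C@@H]2O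
F8 | step 20 | 15-[(trimethylammonio)methyl] derivative of 24, iodide (C15 epimers) | C[N+](C)(C)CC1C(=O)O[C@]2(C)CC[C@@H]1C[C@@H](O)[C@@](C)(O)CC/C=C(/C)CC[C@@H]2O.[I-]
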